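**Strategy**

The cyclohexenone ring (C3a, C4, C5, C6, C7, C7a) bears oxygen on four adjacent carbons, C5 to C7a, followed by the C4 methylene and the quaternary C3a. This is read as dimethyl squarate plus the two carbons of an alkene. A 4-alkenyl-2,3,4-trimethoxycyclobutenone opens on heating to a dienylketene that recloses to the six-membered ring, making the C3a–C7a bond and the quaternary stereocentre in one operation. In the precursor the alkene is exocyclic to a 2-methoxytetrahydropyran, a temporary ring that holds C2 and C3, masks the allyl group and O1, and directs the closure. Aqueous acid then trades this ring for the dihydrofuran; methylenation and conjugate reduction finish the route.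

Key step: step 7

Remark: the locants O1, C2, C3, C3a, C4–C7, C7a of the target are used for the same atoms in all intermediates, and the (S,S) salen catalyst is assumed to show with 3 the facial preference it shows with cis-β-methylstyrene.

**Route**

Step 1
Reactants: 1 5-bromo-1,2,3-trimethoxybenzene; 2 (Z)-prop-1-enylboronic acid
Product: 3 (Z)-1,2,3-trimethoxy-5-(prop-1-enyl)benzene
Conditions: Pd(dppf)Cl2 (3 mol %), K2CO3, dioxane/H2O, 80 °C
Reagents that add atoms: none
Why: Suzuki–Miyaura coupling of an alkenylboronic acid proceeds with retention of the cis geometry, so the (Z)-propenyl arene needed for a cis-epoxide is obtained.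

Step 2
Reactants: 3 (Z)-1,2,3-trimethoxy-5-(prop-1-enyl)benzene
Product: 4 (2R,3S)-2-methyl-3-(3,4,5-trimethoxyphenyl)oxirane (cis)
Conditions: (S,S)-[N,N'-bis(3,5-di-tert-butylsalicylidene)-1,2-cyclohexanediaminato]MnCl (5 mol %), aq. NaOCl (pH 11.3), 4-phenylpyridine N-oxide (cat.), CH2Cl2, 0 °C
Reagents that add atoms: sodium hypochlorite, [Na+].[O-]Cl
Why: Jacobsen epoxidation is at its best with cis-1-arylpropenes; the chiral manganese oxo species delivers oxygen to one enantioface and thereby fixes the absolute configuration of C2 (and of the whole route).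

Step 3
Reactants: 4 (2R,3S)-2-methyl-3-(3,4,5-trimethoxyphenyl)oxirane; 5 ethynyltrimethylsilane
Product: 7 (2R,3R)-3-(3,4,5-trimethoxyphenyl)pent-4-yn-2-ol, via silylated alkynol 6 (not isolated)
Conditions: 5, n-BuLi, THF, −78 °C; BF3·OEt2, then 4, −78 °C; work-up; K2CO3 (cat.), MeOH, rt
Reagents that add atoms: none
Why: BF3-assisted acetylide opening of an aryl epoxide (Yamaguchi-type alkynylation) occurs at the benzylic carbon by SN2 with inversion, which sets C3 while C2 keeps its oxygen and configuration; methanolysis then removes the silyl group.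

Step 4
Reactants: 7 (2R,3R)-3-(3,4,5-trimethoxyphenyl)pent-4-yn-2-ol
Product: 9 (2R,3S,4E)-4-(iodomethylidene)-3-(3,4,5-trimethoxyphenyl)hept-6-en-2-ol (iodine cis to the allyl group), via alkenylalane 8 (not isolated)
Conditions: allyl(i-Bu)2Al (3 equiv), Cp2ZrCl2 (0.2 equiv), ClCH2CH2Cl, 0 °C to rt; then I2, THF, −30 to 0 °C
Reagents that add atoms: allyldiisobutylaluminium, C=CC[Al](CC(C)C)CC(C)C; iodine, [I][I]
Why: Zirconium-catalysed allylalumination of a terminal alkyne (Negishi-type carboalumination) adds allyl to the internal carbon and aluminium to the terminal carbon in a syn fashion, and iodinolysis with retention gives the iodoalkene of defined geometry without touching a stereocentre.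

Step 5
Reactants: 9 (2R,3S,4E)-4-(iodomethylidene)-3-(3,4,5-trimethoxyphenyl)hept-6-en-2-ol
Product: 11 (2S,4E,5S,6R)-4-(iodomethylidene)-2-methoxy-6-methyl-5-(3,4,5-trimethoxyphenyl)oxane (2-methoxy axial; 5-aryl and 6-methyl equatorial), via lactol 10 (not isolated)
Conditions: OsO4 (2 mol %), NaIO4, 2,6-lutidine, dioxane/H2O, rt; then MeOH, PPTS (cat.), rt
Reagents that add atoms: methanol, CO
Why: Lemieux–Johnson cleavage takes the monosubstituted alkene in preference to the iodoalkene, the aldehyde is trapped by the C2 hydroxyl as a six-membered lactol, and Fischer-type acetalisation under equilibrium should give mainly the anomer with axial methoxy (anomeric effect).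

Step 6
Reactants: 11 (2S,4E,5S,6R)-4-(iodomethylidene)-2-methoxy-6-methyl-5-(3,4,5-trimethoxyphenyl)oxane; 12 dimethyl squarate (3,4-dimethoxycyclobut-3-ene-1,2-dione)
Product: 15 2,3,4-trimethoxy-4-{(E)-[(2S,5R,6R)-2-methoxy-6-methyl-5-(3,4,5-trimethoxyphenyl)oxan-4-ylidene]methyl}cyclobut-2-en-1-one (both epimers at the cyclobutenone C4; ring configuration as in 11), via alkenyllithium 13 (not isolated), via lithium alkoxide 14 (not isolated)
Conditions: t-BuLi (2.1 equiv), Et2O, −78 °C; 12, THF, −78 °C; MeOTf, −78 to 0 °C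
Reagents that add atoms: methyl trifluoromethanesulfonate, COS(=O)(=O)C(F)(F)F
Why: Iodine–lithium exchange with retention of alkene geometry, 1,2-addition to one carbonyl of the squarate and O-methylation of the alkoxide is the standard entry to 4-alkenyl-4-alkoxycyclobutenones; the new carbinol centre forms as a mixture that the next step erases.

Step 7
Reactants: 15 2,3,4-trimethoxy-4-{(E)-[(2S,5R,6R)-2-methoxy-6-methyl-5-(3,4,5-trimethoxyphenyl)oxan-4-ylidene]methyl}cyclobut-2-en-1-one
Product: 17 (1S,2R,4S,6R)-4,8,9,10-tetramethoxy-2-methyl-1-(3,4,5-trimethoxyphenyl)-3-oxaspiro[5.5]undeca-8,10-dien-7-one (spiro carbon = C3a; ring carbonyl carbon = C7a, trans to the aryl group on the tetrahydropyran), via dienylketene 16 (not isolated)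
Conditions: toluene (0.01 M, degassed), 110 °C
Reagents that add atoms: none
Why: Heating cleaves the C1–C4 bond of the cyclobutenone by conrotatory 4π electrocyclic opening, the 4-methoxy donor rotating outward so that the alkenyl arm turns inward to give the (Z)-dienylketene 16, whose ketene carbon then bonds to the exocyclic alkene carbon in a 6π electrocyclisation; the four-membered ring (future C5, C6, C7, C7a) thus grows by the two alkene carbons (future C4 and C3a) into the cyclohexa-2,4-dienone. The closest known reaction type is the thermal rearrangement of squarate-derived 4-alkenylcyclobutenones to cyclohexadienones and hydroquinones (Moore rearrangement), which stops at a stable 6,6-disubstituted dienone when the alkene terminus is fully substituted. One ring is closed, the six-membered carbocycle, by 6π electrocyclisation forming the C7a–C3a bond, and this makes C3a a spiro centre. C3a is controlled by the tetrahydropyran chair: methyl and aryl are equatorial, the axial anomeric methoxy group shields the axial face of the exocyclic alkene (as in additions to 3-keto α-glycosides), and the ketene carbon should therefore enter on the equatorial face, anti to the neighbouring aryl group, which is the C3a configuration of the target. The step needs torquoselectivity, secured by the 4-methoxy group, and facial selectivity, secured by the temporary ring, while the two C4 epimers of 15 converge because that centre becomes trigonal. The allyl group is carried as the acetal because a free 6-allyl-2,4-dienone would be open to Cope and retro-Claisen shifts at this temperature.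

Step 8
Reactants: 17 (1S,2R,4S,6R)-4,8,9,10-tetramethoxy-2-methyl-1-(3,4,5-trimethoxyphenyl)-3-oxaspiro[5.5]undeca-8,10-dien-7-one
Product: 18 2-[(2R,3S,3aR)-5,7-dimethoxy-2-methyl-6-oxo-3-(3,4,5-trimethoxyphenyl)-2,3-dihydro-1-benzofuran-3a(6H)-yl]acetaldehyde
Conditions: 1 M aq. HCl/THF (1:4), rt
Reagents that add atoms: water, O
Why: Aqueous acid hydrolyses the 2-deoxyglycoside-type acetal (freeing the aldehyde and the C2 hydroxyl) and the C6 methoxy of the vinylogous ester, and the hydroxyl then closes on C7a by 5-exo cyclodehydration to the cyclic vinylogous ester, the expected thermodynamic sink; no stereocentre is touched.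

Step 9
Reactants: 18 2-[(2R,3S,3aR)-5,7-dimethoxy-2-methyl-6-oxo-3-(3,4,5-trimethoxyphenyl)-2,3-dihydro-1-benzofuran-3a(6H)-yl]acetaldehyde
Product: 19 (2R,3S,3aR)-3a-allyl-5,7-dimethoxy-2-methyl-3-(3,4,5-trimethoxyphenyl)-3,3a-dihydro-1-benzofuran-6(2H)-one
Conditions: Ph3PCH3Br, KN(SiMe3)2, THF, −78 to 0 °C
Reagents that add atoms: methyltriphenylphosphonium bromide, C[P+](c1ccccc1)(c1ccccc1)c1ccccc1.[Br-]
Why: Wittig methylenation takes the unhindered aldehyde and leaves the cross-conjugated, doubly vinylogous ketone untouched, which restores the allyl group.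

Step 10
Reactants: 19 (2R,3S,3aR)-3a-allyl-5,7-dimethoxy-2-methyl-3-(3,4,5-trimethoxyphenyl)-3,3a-dihydro-1-benzofuran-6(2H)-one
Product: 21 (2R,3S,3aS,5S)-3a-allyl-5,7-dimethoxy-2-methyl-3-(3,4,5-trimethoxyphenyl)-3,3a,4,5-tetrahydro-1-benzofuran-6(2H)-one, via C5 epimer 20 (not isolated)
Conditions: [(Ph3P)CuH]6 (0.4 equiv), H2O (5 equiv), benzene, rt; then DBU (0.2 equiv), CH2Cl2, rt
Reagents that add atoms: none
Why: Conjugate reduction with Stryker's reagent delivers hydride to C4 of the α-methoxy enone and spares the tetrasubstituted β-alkoxy enone and the terminal alkene, and base equilibration of the α-methoxy ketone should funnel both C5 epimers to the 5S isomer, whose methoxy group is equatorial and trans to the pseudoaxial allyl group.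

**Compound list**

1 | 5-bromo-1,2,3-trimethoxybenzene | COc1cc(Br)cc(OC)c1OC | starting material
2 | (Z)-prop-1-enylboronic acid | C/C=C\B(O)O | starting material
3 | (Z)-1,2,3-trimethoxy-5-(prop-1-enyl)benzene | C/C=C\c1cc(OC)c(OC)c(OC)c1 | intermediate
4 | (2R,3S)-2-methyl-3-(3,4,5-trimethoxyphenyl)oxirane (cis) | C[C@H]1O[C@H]1c2cc(OC)c(OC)c(OC)c2 | intermediate
5 | ethynyltrimethylsilane | C#C[Si](C)(C)C | starting material
6 | (2R,3S)-3-(3,4,5-trimethoxyphenyl)-5-(trimethylsilyl)pent-4-yn-2-ol (same spatial arrangement as 7) | O[C@H](C)[C@H](C#C[Si](C)(C)C)c1cc(OC)c(OC)c(OC)c1 | intermediate (not isolated)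
7 | (2R,3R)-3-(3,4,5-trimethoxyphenyl)pent-4-yn-2-ol | O[C@H](C)[C@H](C#C)c1cc(OC)c(OC)c(OC)c1 | intermediate
8 | alkenylalane: O-diisobutylaluminium alkoxide of 9 with Al(i-Bu)2 in place of iodine (aluminium cis to allyl) | CC(C)C[Al](CC(C)C)O[C@H](C)[C@H](/C(CC=C)=C/[Al](CC(C)C)CC(C)C)c1cc(OC)c(OC)c(OC)c1 | intermediate (not isolated)
9 | (2R,3S,4E)-4-(iodomethylidene)-3-(3,4,5-trimethoxyphenyl)hept-6-en-2-ol | O[C@H](C)[C@H](/C(CC=C)=C/I)c1cc(OC)c(OC)c(OC)c1 | intermediate
10 | (4E,5S,6R)-4-(iodomethylidene)-6-methyl-5-(3,4,5-trimethoxyphenyl)oxan-2-ol (lactol, both anomers) | OC1C/C(=C\I)[C@H](c2cc(OC)c(OC)c(OC)c2)[C@@H](C)O1 | intermediate (not isolated)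
11 | (2S,4E,5S,6R)-4-(iodomethylidene)-2-methoxy-6-methyl-5-(3,4,5-trimethoxyphenyl)oxane | CO[C@@H]1C/C(=C\I)[C@H](c2cc(OC)c(OC)c(OC)c2)[C@@H](C)O1 | intermediate
12 | dimethyl squarate (3,4-dimethoxycyclobut-3-ene-1,2-dione) | COC1=C(OC)C(=O)C1=O | starting material
13 | alkenyllithium: 11 with lithium in place of iodine | CO[C@@H]1C/C(=C\[Li])[C@H](c2cc(OC)c(OC)c(OC)c2)[C@@H](C)O1 | intermediate (not isolated)
14 | lithium alkoxide of the 4-hydroxy analogue of 15 (both C4 epimers) | CO[C@@H]1C/C(=C\C2([O-])C(OC)=C(OC)C2=O)[C@H](c3cc(OC)c(OC)c(OC)c3)[C@@H](C)O1.[Li+] | intermediate (not isolated)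
15 | 2,3,4-trimethoxy-4-{(E)-[(2S,5R,6R)-2-methoxy-6-methyl-5-(3,4,5-trimethoxyphenyl)oxan-4-ylidene]methyl}cyclobut-2-en-1-one (both C4 epimers) | CO[C@@H]1C/C(=C\C2(OC)C(OC)=C(OC)C2=O)[C@H](c3cc(OC)c(OC)c(OC)c3)[C@@H](C)O1 | intermediate
16 | (3Z)-2,3,4-trimethoxy-5-[2-methoxy-6-methyl-5-(3,4,5-trimethoxyphenyl)oxan-4-ylidene]penta-1,3-dien-1-one (ring configuration as in 11; ketene chain cis to the ring CH2) | O=C=C(OC)/C(OC)=C(OC)\C=C1/C[C@@H](OC)O[C@H](C)[C@H]1c2cc(OC)c(OC)c(OC)c2 | intermediate (not isolated)
17 | (1S,2R,4S,6R)-4,8,9,10-tetramethoxy-2-methyl-1-(3,4,5-trimethoxyphenyl)-3-oxaspiro[5.5]undeca-8,10-dien-7-one | CO[C@@H]1C[C@]2(C=C(OC)C(OC)=C(OC)C2=O)[C@H](c3cc(OC)c(OC)c(OC)c3)[C@@H](C)O1 | intermediate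
18 | 2-[(2R,3S,3aR)-5,7-dimethoxy-2-methyl-6-oxo-3-(3,4,5-trimethoxyphenyl)-2,3-dihydro-1-benzofuran-3a(6H)-yl]acetaldehyde | O=CC[C@@]12C=C(OC)C(=O)C(OC)=C1O[C@H](C)[C@H]2c1cc(OC)c(OC)c(OC)c1 | intermediate
19 | (2R,3S,3aR)-3a-allyl-5,7-dimethoxy-2-methyl-3-(3,4,5-trimethoxyphenyl)-3,3a-dihydro-1-benzofuran-6(2H)-one | C=CC[C@@]12C=C(OC)C(=O)C(OC)=C1O[C@H](C)[C@H]2c1cc(OC)c(OC)c(OC)c1 | intermediate
20 | (2R,3S,3aS,5R)-3a-allyl-5,7-dimethoxy-2-methyl-3-(3,4,5-trimethoxyphenyl)-3,3a,4,5-tetrahydro-1-benzofuran-6(2H)-one (C5 epimer of 21) | C=CC[C@@]12C[C@@H](OC)C(=O)C(OC)=C1O[C@H](C)[C@H]2c1cc(OC)c(OC)c(OC)c1 | intermediate (not isolated)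
21 | (2R,3S,3aS,5S)-3a-allyl-5,7-dimethoxy-2-methyl-3-(3,4,5-trimethoxyphenyl)-3,3a,4,5-tetrahydro-1-benzofuran-6(2H)-one | C=CC[C@@]12C[C@H](OC)C(=O)C(OC)=C1O[C@H](C)[C@H]2c1cc(OC)c(OC)c(OC)c1 | target

**Step count and risks**

Total step count: 10. Longest linear sequence: 10 steps (1 to 21).

Steps most likely to fail:

Step 7. The face selectivity of the closure rests on the axial anomeric methoxy group and could erode; in addition the linear 2,4-dienone may be consumed by thermal Diels–Alder dimerisation, or the dienylketene may be diverted by a hydrogen shift before it closes on the fully substituted alkene carbon. The fallback addresses the second and third processes and sets out from 11 (with 12). The exchange and addition of step 6 are quenched with aqueous NH4Cl instead of MeOTf, which gives the 4-hydroxycyclobutenone F1. Thermolysis of this free alcohol (toluene, 100 °C) follows the same ring expansion, but the dienol formed tautomerises at once to the cyclohex-2-ene-1,4-dione F2, which is no longer a diene. O-Methylation of its only enolisable ketone (KN(SiMe3)2, MeOTf, THF/DMPU, −78 °C) comes back to the route at 17.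

Step 3. Ionisation of the BF3-activated cis-aryl epoxide may compete with direct displacement, which would erode the inversion at C3 or lead to rearranged carbonyl compounds. The fallback reverses the polarity and sets out from 1. Its Grignard reagent (Mg, THF) with CuI (cat.) opens (2R,3R)-2,3-epoxybutan-1-ol at C2 with inversion to give the diol F3. Chemoselective oxidation of the primary hydroxyl (TEMPO, PhI(OAc)2) gives the hydroxy aldehyde F4, and immediate homologation with dimethyl (1-diazo-2-oxopropyl)phosphonate (K2CO3, MeOH, 0 °C) comes back to the route at 7.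

Step 4. The carbometalation may place part of the allyl group on the terminal alkyne carbon, or the alkenylalane may be protonated before iodinolysis. The fallback sets out from 7. Palladium-catalysed bromoallylation (PdBr2(PhCN)2, allyl bromide, rt; syn bromopalladation, allyl insertion, β-bromide elimination) gives the bromo diene F5. The operations of step 5 convert it into the bromo acetal F6, and bromine–lithium exchange (t-BuLi), addition to 12 and MeOTf as in step 6 come back to the route at 15.

**Further compounds**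

F1 | step 7 | 4-hydroxy-2,3-dimethoxy-4-{(E)-[(2S,5R,6R)-2-methoxy-6-methyl-5-(3,4,5-trimethoxyphenyl)oxan-4-ylidene]methyl}cyclobut-2-en-1-one (both C4 epimers) | CO[C@@H]1C/C(=C\C2(O)C(OC)=C(OC)C2=O)[C@H](c3cc(OC)c(OC)c(OC)c3)[C@@H](C)O1
F2 | step 7 | (1S,2R,4S,6S)-4,8,9-trimethoxy-2-methyl-1-(3,4,5-trimethoxyphenyl)-3-oxaspiro[5.5]undec-8-ene-7,10-dione | CO[C@@H]1C[C@]2(CC(=O)C(OC)=C(OC)C2=O)[C@H](c3cc(OC)c(OC)c(OC)c3)[C@@H](C)O1
F3 | step 3 | (2S,3R)-2-(3,4,5-trimethoxyphenyl)butane-1,3-diol | O[C@H](C)[C@H](CO)c1cc(OC)c(OC)c(OC)c1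
F4 | step 3 | (2R,3R)-3-hydroxy-2-(3,4,5-trimethoxyphenyl)butanal | O[C@H](C)[C@H](C=O)c1cc(OC)c(OC)c(OC)c1
F5 | step 4 | (2R,3S,4E)-4-(bromomethylidene)-3-(3,4,5-trimethoxyphenyl)hept-6-en-2-ol | O[C@H](C)[C@H](/C(CC=C)=C/Br)c1cc(OC)c(OC)c(OC)c1
F6 | step 4 | (2S,4E,5S,6R)-4-(bromomethylidene)-2-methoxy-6-methyl-5-(3,4,5-trimethoxyphenyl)oxane | CO[C@@H]1C/C(=C\Br)[C@H](c2cc(OC)c(OC)c(OC)c2)[C@@H](C)O1
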